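## Retrosynthetic overview

1. The C8 ester and the free C6–OH are released in one event: a cyclic carbonate bridging O6 and O8 is opened with 3,4,5-trimethoxyphenyllithium, so the carbonate carbon becomes the ester C=O.
2. The ten-membered ring is closed at C9–C10 (sp3–sp2) by an intramolecular nickel-catalysed reductive coupling of a primary alkyl iodide with a (Z)-vinyl iodide, not by olefin metathesis or a vinyl–aldehyde addition.
3. C8–O and C9–I come from an iodocarbonate cyclisation (1,3-syn); C6 and C7 from an anti-selective γ-isopropyl-allylboration of an epoxy aldehyde; C4 and C5 from a Sharpless epoxidation.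
4. The (Z)-C1=C10 geometry is fixed early by a Stork–Zhao iodo-olefination of an aldehyde cut out of geranyl acetate, which also supplies the (E)-C4=C5 unit.
5. Ring order: oxirane, then 1,3-dioxan-2-one, then the cyclodecene; the dioxanone is opened in the last step.

Assumption: ring and chain positions are named with germacrane numbering (ring C1–C10, C1=C10 alkene, C4–C5 epoxide, C6–OH, C7–isopropyl, C8–ester); D-(−)-diethyl tartrate and (R)-TRIP are taken as purchasable.

## Route

Step 1
Reactants: 1 geranyl acetate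
Product: 2 (2E)-5-(3,3-dimethyloxiran-2-yl)-3-methylpent-2-en-1-yl acetate (racemic at the oxirane CH)
Conditions: mCPBA (1.05 equiv), CH2Cl2, 0 °C
Reagents that add atoms: mCPBA (3-chloroperoxybenzoic acid), OOC(=O)c1cccc(Cl)c1
Why: Prilezhaev epoxidation picks the electron-rich distal trisubstituted alkene over the 2,3-alkene deactivated by the allylic acetate; the new stereocentre is cut out in step 2.

Step 2
Reactants: 2 (2E)-5-(3,3-dimethyloxiran-2-yl)-3-methylpent-2-en-1-yl acetate
Product: 4 (2E)-3-methyl-6-oxohex-2-en-1-yl acetate, via diol 3 (not isolated)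
Conditions: H5IO6, THF/H2O, 0 °C to rt
Reagents that add atoms: water, O (taken up in diol 3)
Why: One-pot epoxide hydrolysis and Malaprade glycol cleavage excises acetone and leaves the C1 aldehyde with the (E)-allylic acetate untouched.

Step 3
Reactants: 4 (2E)-3-methyl-6-oxohex-2-en-1-yl acetate
Product: 5 (2E,6Z)-7-iodo-3-methylocta-2,6-dien-1-yl acetate
Conditions: EtPPh3I, n-BuLi, THF, 0 °C; I2, −78 °C; NaN(SiMe3)2, −20 °C; then 4, −78 °C to rt
Reagents that add atoms: ethyltriphenylphosphonium iodide, CC[P+](c1ccccc1)(c1ccccc1)c1ccccc1.[I-]; iodine, II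
Why: Stork–Zhao iodo-Wittig olefination with the α-iodoethylidene ylide gives the trisubstituted vinyl iodide with iodine cis to the chain under kinetic control, which fixes the Z geometry of the later C1=C10 bond.

Step 4
Reactants: 5 (2E,6Z)-7-iodo-3-methylocta-2,6-dien-1-yl acetate
Product: 6 (2E,6Z)-7-iodo-3-methylocta-2,6-dien-1-ol
Conditions: K2CO3 (cat.), MeOH, rt
Reagents that add atoms: none
Why: Base-catalysed transesterification (methanolysis) frees the primary allylic alcohol without touching the vinyl iodide.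

Step 5
Reactants: 6 (2E,6Z)-7-iodo-3-methylocta-2,6-dien-1-ol
Product: 7 [(2R,3R)-3-[(3Z)-4-iodopent-3-en-1-yl]-3-methyloxiran-2-yl]methanol
Conditions: Ti(OiPr)4 (10 mol%), D-(−)-diethyl tartrate (12 mol%), t-BuOOH, 4 Å MS, CH2Cl2, −20 °C
Reagents that add atoms: tert-butyl hydroperoxide, CC(C)(C)OO
Why: Sharpless asymmetric epoxidation of a geraniol-type (E)-allylic alcohol with the D-(−)-tartrate gives the (2R,3R)-trans-epoxide, setting C4 (R) and C5 (R) by reagent control.

Step 6
Reactants: 7 [(2R,3R)-3-[(3Z)-4-iodopent-3-en-1-yl]-3-methyloxiran-2-yl]methanol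
Product: 8 (2S,3R)-3-[(3Z)-4-iodopent-3-en-1-yl]-3-methyloxirane-2-carbaldehyde
Conditions: Dess–Martin periodinane, pyridine, CH2Cl2, 0 °C
Reagents that add atoms: none
Why: Buffered Dess–Martin oxidation gives the epoxy aldehyde without epimerisation because the oxirane α-carbon does not enolise (the descriptor changes only through priorities).

Step 7
Reactants: 9 3-methylbut-1-yne
Product: 10 4,4,5,5-tetramethyl-2-[(1E)-3-methylbut-1-en-1-yl]-1,3,2-dioxaborolane
Conditions: HBpin, Cp2Zr(H)Cl (5 mol%), Et3N (10 mol%), neat, 60 °C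
Reagents that add atoms: pinacolborane, [H]B1OC(C)(C)C(C)(C)O1
Why: Zirconocene-catalysed syn hydroboration of the terminal alkyne gives the (E)-alkenylboronate only.

Step 8
Reactants: 10 4,4,5,5-tetramethyl-2-[(1E)-3-methylbut-1-en-1-yl]-1,3,2-dioxaborolane
Product: 12 4,4,5,5-tetramethyl-2-[(2E)-4-methylpent-2-en-1-yl]-1,3,2-dioxaborolane, via chloromethyl borate complex 11 (not isolated)
Conditions: BrCH2Cl, n-BuLi, THF, −78 °C to rt
Reagents that add atoms: bromochloromethane, ClCBr
Why: Matteson homologation: LiCH2Cl adds to boron and the alkenyl group migrates 1,2 with loss of chloride and retention of the E geometry, giving the (E)-γ-isopropyl-allylboronate.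

Step 9
Reactants: 8 (2S,3R)-3-[(3Z)-4-iodopent-3-en-1-yl]-3-methyloxirane-2-carbaldehyde; 12 4,4,5,5-tetramethyl-2-[(2E)-4-methylpent-2-en-1-yl]-1,3,2-dioxaborolane
Product: 14 (1R,2R)-1-[(2R,3R)-3-[(3Z)-4-iodopent-3-en-1-yl]-3-methyloxiran-2-yl]-2-(propan-2-yl)but-3-en-1-ol, via borate ester 13 (not isolated)
Conditions: (R)-TRIP [(R)-3,3′-bis(2,4,6-triisopropylphenyl)-1,1′-binaphthyl-2,2′-diyl hydrogen phosphate] (5 mol%), 4 Å MS, toluene, −30 °C; aq. NaHCO3 work-up
Reagents that add atoms: none
Why: Chiral-phosphoric-acid-catalysed allylboration through a closed chair (Zimmerman–Traxler) transition state: the (E)-boronate gives the anti C6–OH/C7–isopropyl pair, and (R)-TRIP sends the allyl group to the Re face, reinforcing the Felkin–Anh (erythro) preference of the epoxy aldehyde, so C6 (R) and C7 are set together.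

Step 10
Reactants: 14 (1R,2R)-1-[(2R,3R)-3-[(3Z)-4-iodopent-3-en-1-yl]-3-methyloxiran-2-yl]-2-(propan-2-yl)but-3-en-1-ol
Product: 15 tert-butyl (1R,2R)-1-[(2R,3R)-3-[(3Z)-4-iodopent-3-en-1-yl]-3-methyloxiran-2-yl]-2-(propan-2-yl)but-3-en-1-yl carbonate
Conditions: Boc2O, DMAP (0.3 equiv), MeCN, rt
Reagents that add atoms: di-tert-butyl dicarbonate, CC(C)(C)OC(=O)OC(=O)OC(C)(C)C
Why: DMAP-catalysed tert-butoxycarbonylation of the secondary alcohol installs the internal oxygen nucleophile for step 11 under non-basic conditions that avoid Payne rearrangement.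

Step 11
Reactants: 15 tert-butyl (1R,2R)-1-[(2R,3R)-3-[(3Z)-4-iodopent-3-en-1-yl]-3-methyloxiran-2-yl]-2-(propan-2-yl)but-3-en-1-yl carbonate
Product: 16 (4S,5S,6R)-4-(iodomethyl)-6-[(2R,3R)-3-[(3Z)-4-iodopent-3-en-1-yl]-3-methyloxiran-2-yl]-5-(propan-2-yl)-1,3-dioxan-2-one
Conditions: IBr, toluene, −85 °C
Reagents that add atoms: iodine monobromide, IBr
Why: Iodocarbonate cyclisation (Bartlett–Cardillo type): the carbonate carbonyl oxygen attacks the iodonium ion of the terminal alkene through a chair with all three substituents equatorial, giving the 4,6-cis (1,3-syn) carbonate with the 5-isopropyl trans to both and so setting C8, while the electron-poor iodoalkene is left alone.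

Step 12
Reactants: 16 (4S,5S,6R)-4-(iodomethyl)-6-[(2R,3R)-3-[(3Z)-4-iodopent-3-en-1-yl]-3-methyloxiran-2-yl]-5-(propan-2-yl)-1,3-dioxan-2-one
Product: 17 (1(10)Z,4R,5R,6R,7R,8R)-4,5-epoxygermacr-1(10)-ene-6,8-diyl carbonate (cyclic carbonate bridging O6 and O8 of the ten-membered ring)
Conditions: NiBr2(dme) (20 mol%), 4,4′-di-tert-butyl-2,2′-bipyridine (25 mol%), Mn powder (3 equiv), DMA, 25 °C, syringe-pump addition to 2 mM
Reagents that add atoms: none
Why: Proposed new method: zerovalent nickel inserts into the vinyl C–I bond, the primary iodide is turned into the C9 radical by iodine-atom abstraction at monovalent nickel, the radical is caught by the vinylnickel centre of the same molecule (an eleven-membered nickelacycle) and reductive elimination from trivalent nickel closes the ten-membered ring with the Z geometry kept, no carbanionic alkylmetal being formed that could expel the β-carbonate oxygen; the closest known reaction type is the intermolecular nickel/bipyridine/Mn reductive cross-electrophile coupling of alkenyl halides with primary alkyl iodides, run here intramolecularly at high dilution.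

Step 13
Reactants: 17 (1(10)Z,4R,5R,6R,7R,8R)-4,5-epoxygermacr-1(10)-ene-6,8-diyl carbonate; 18 5-bromo-1,2,3-trimethoxybenzene
Product: 21 (1(10)Z,4R,5R,6R,7S,8R)-4,5-epoxy-6-hydroxygermacr-1(10)-en-8-yl 3,4,5-trimethoxybenzoate (CNP0260213.8), via aryllithium 19 (not isolated), via lithium hemiorthoester 20 (not isolated)
Conditions: n-BuLi, THF, −78 °C (on 18); add to 17, THF, −78 °C; AcOH, −78 °C
Reagents that add atoms: none
Why: Nucleophilic acyl substitution of a cyclic carbonate by an aryllithium (carbonate-to-hydroxy-benzoate opening): the tetrahedral adduct breaks down by loss of the less basic C6 alkoxide, which sits next to the epoxide and is chelated to lithium, so the aroyl group stays on O8 and no stereocentre is touched.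

## Compound list

1 | geranyl acetate, (2E)-3,7-dimethylocta-2,6-dien-1-yl acetate | CC(C)=CCC/C(C)=C/COC(C)=O | starting material
2 | (2E)-5-(3,3-dimethyloxiran-2-yl)-3-methylpent-2-en-1-yl acetate (racemic) | CC(=O)OC/C=C(\C)CCC1OC1(C)C | intermediate
3 | (2E)-6,7-dihydroxy-3,7-dimethyloct-2-en-1-yl acetate (racemic) | CC(=O)OC/C=C(\C)CCC(O)C(C)(C)O | intermediate (not isolated)
4 | (2E)-3-methyl-6-oxohex-2-en-1-yl acetate | CC(=O)OC/C=C(\C)CCC=O | intermediate
5 | (2E,6Z)-7-iodo-3-methylocta-2,6-dien-1-yl acetate | CC(=O)OC/C=C(\C)CC/C=C(/C)I | intermediate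
6 | (2E,6Z)-7-iodo-3-methylocta-2,6-dien-1-ol | OC/C=C(\C)CC/C=C(/C)I | intermediate
7 | [(2R,3R)-3-[(3Z)-4-iodopent-3-en-1-yl]-3-methyloxiran-2-yl]methanol | C/C(I)=C/CC[C@@]1(C)O[C@@H]1CO | intermediate
8 | (2S,3R)-3-[(3Z)-4-iodopent-3-en-1-yl]-3-methyloxirane-2-carbaldehyde | C/C(I)=C/CC[C@@]1(C)O[C@@H]1C=O | intermediate
9 | 3-methylbut-1-yne | CC(C)C#C | starting material
10 | 4,4,5,5-tetramethyl-2-[(1E)-3-methylbut-1-en-1-yl]-1,3,2-dioxaborolane | CC(C)/C=C/B1OC(C)(C)C(C)(C)O1 | intermediate
11 | lithium chloromethyl[(1E)-3-methylbut-1-en-1-yl](pinacolato)borate | [Li+].CC(C)/C=C/[B-]1(CCl)OC(C)(C)C(C)(C)O1 | intermediate (not isolated)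
12 | 4,4,5,5-tetramethyl-2-[(2E)-4-methylpent-2-en-1-yl]-1,3,2-dioxaborolane | CC(C)/C=C/CB1OC(C)(C)C(C)(C)O1 | intermediate
13 | O-(pinacolatoboryl) derivative of 14, 2-{[(1R,2R)-1-[(2R,3R)-3-[(3Z)-4-iodopent-3-en-1-yl]-3-methyloxiran-2-yl]-2-(propan-2-yl)but-3-en-1-yl]oxy}-4,4,5,5-tetramethyl-1,3,2-dioxaborolane | C/C(I)=C/CC[C@@]1(C)O[C@@H]1[C@H](OB2OC(C)(C)C(C)(C)O2)[C@H](C(C)C)C=C | intermediate (not isolated)
14 | (1R,2R)-1-[(2R,3R)-3-[(3Z)-4-iodopent-3-en-1-yl]-3-methyloxiran-2-yl]-2-(propan-2-yl)but-3-en-1-ol | C/C(I)=C/CC[C@@]1(C)O[C@@H]1[C@H](O)[C@H](C(C)C)C=C | intermediate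
15 | tert-butyl (1R,2R)-1-[(2R,3R)-3-[(3Z)-4-iodopent-3-en-1-yl]-3-methyloxiran-2-yl]-2-(propan-2-yl)but-3-en-1-yl carbonate | C/C(I)=C/CC[C@@]1(C)O[C@@H]1[C@H](OC(=O)OC(C)(C)C)[C@H](C(C)C)C=C | intermediate
16 | (4S,5S,6R)-4-(iodomethyl)-6-[(2R,3R)-3-[(3Z)-4-iodopent-3-en-1-yl]-3-methyloxiran-2-yl]-5-(propan-2-yl)-1,3-dioxan-2-one | C/C(I)=C/CC[C@@]1(C)O[C@@H]1[C@@H]2OC(=O)O[C@H](CI)[C@H]2C(C)C | intermediate
17 | (1(10)Z,4R,5R,6R,7R,8R)-4,5-epoxygermacr-1(10)-ene-6,8-diyl carbonate | C/C1=C/CC[C@@]2(C)O[C@@H]2[C@@H]3OC(=O)O[C@H](C1)[C@H]3C(C)C | intermediate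
18 | 5-bromo-1,2,3-trimethoxybenzene | COc1cc(Br)cc(OC)c1OC | starting material
19 | (3,4,5-trimethoxyphenyl)lithium | [Li]c1cc(OC)c(OC)c(OC)c1 | intermediate (not isolated)
20 | lithium salt of the 2-aryl-2-hydroxy-1,3-dioxane (hemiorthoester) formed from 17 and 19 | C/C1=C/CC[C@@]2(C)O[C@@H]2[C@@H]3OC([O-])(c4cc(OC)c(OC)c(OC)c4)O[C@H](C1)[C@H]3C(C)C.[Li+] | intermediate (not isolated)
21 | (1(10)Z,4R,5R,6R,7S,8R)-4,5-epoxy-6-hydroxygermacr-1(10)-en-8-yl 3,4,5-trimethoxybenzoate, i.e. (1R,4Z,7R,8S,9R,10R)-9-hydroxy-1,5-dimethyl-8-(propan-2-yl)-11-oxabicyclo[8.1.0]undec-4-en-7-yl 3,4,5-trimethoxybenzoate | COc1cc(C(=O)O[C@@H]2C/C(C)=C\CC[C@@]3(C)O[C@@H]3[C@H](O)[C@@H]2C(C)C)cc(OC)c1OC | target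

## Step count and risks

Total step count: 13 (11 in the main line, 2 for allylboronate 12).
Longest linear sequence: 11 steps (1 to 21 through steps 1–6 and 9–13).

Steps most likely to fail:

Step 12 (reductive macrocyclisation). The ring closure is unprecedented in intramolecular form; oligomerisation, simple reduction of the C9–I bond or loss of the β-carbonate could win. The fallback sets out from 15 and comes back to the route at 17. The terminal alkene of 15 is diborated enantioselectively with B2pin2 (Pt(dba)3, taddol-derived phosphonite chosen for the (3R)-boronate, THF, 60 °C) to give the bis(boronate) tert-butyl (1R,2S,3R)-1-[(2R,3R)-3-[(3Z)-4-iodopent-3-en-1-yl]-3-methyloxiran-2-yl]-2-(propan-2-yl)-3,4-bis(4,4,5,5-tetramethyl-1,3,2-dioxaborolan-2-yl)butyl carbonate F1. Only its primary C–B bond enters an intramolecular Suzuki–Miyaura coupling with the (Z)-vinyl iodide (Pd(OAc)2, RuPhos, K3PO4, THF/H2O, 70 °C, high dilution), which closes the same C9–C10 bond by a two-electron palladium cycle and gives the macrocyclic secondary boronate tert-butyl (1(10)Z,4R,5R,6R,7S,8R)-4,5-epoxy-8-(4,4,5,5-tetramethyl-1,3,2-dioxaborolan-2-yl)germacr-1(10)-en-6-yl carbonate F2. NaBO3 oxidation with retention gives the hydroxy carbonate tert-butyl (1(10)Z,4R,5R,6R,7R,8R)-4,5-epoxy-8-hydroxygermacr-1(10)-en-6-yl carbonate F3, and NaH in THF lets the C8 alkoxide close onto the neighbouring tert-butyl carbonate with loss of tert-butoxide to give 17.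

Step 13 (carbonate opening). The aroyl group could end up on O6, or a second aryllithium could add. The fallback sets out from 17 and comes back at 21. The carbonate is removed by methanolysis (K2CO3, MeOH, 0 °C) to give the diol (1(10)Z,4R,5R,6R,7R,8R)-4,5-epoxygermacr-1(10)-ene-6,8-diol F4. The less hindered C8–OH is then acylated selectively with 3,4,5-trimethoxybenzoyl chloride and 2,4,6-collidine in CH2Cl2 at −40 °C; the C6–OH is flanked by the epoxide and the isopropyl-bearing carbon and is hydrogen-bonded to the epoxide oxygen. This is a classical diol differentiation in place of the carbonate-to-ester opening.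

Step 9 (catalytic allylboration). The acid catalyst could open the epoxy aldehyde, or the bulky γ-isopropyl boronate could react with poor facial control. The fallback sets out from 8 and comes back at 14. It is a Nozaki–Hiyama allylation with (E)-1-bromo-4-methylpent-2-ene and CrCl2 in THF at 0 °C: the γ-substituted allylchromium reagent adds through a chair transition state to give the anti adduct, with facial control coming from the Felkin–Anh preference of the epoxy aldehyde instead of from a chiral acid. It makes no compound outside the list (F0).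

## Further compounds

F1 | step 12 | tert-butyl (1R,2S,3R)-1-[(2R,3R)-3-[(3Z)-4-iodopent-3-en-1-yl]-3-methyloxiran-2-yl]-2-(propan-2-yl)-3,4-bis(4,4,5,5-tetramethyl-1,3,2-dioxaborolan-2-yl)butyl carbonate | C/C(I)=C/CC[C@@]1(C)O[C@@H]1[C@H](OC(=O)OC(C)(C)C)[C@H](C(C)C)[C@@H](CB2OC(C)(C)C(C)(C)O2)B3OC(C)(C)C(C)(C)O3
F2 | step 12 | tert-butyl (1(10)Z,4R,5R,6R,7S,8R)-4,5-epoxy-8-(4,4,5,5-tetramethyl-1,3,2-dioxaborolan-2-yl)germacr-1(10)-en-6-yl carbonate | C/C1=C/CC[C@@]2(C)O[C@@H]2[C@H](OC(=O)OC(C)(C)C)[C@H](C(C)C)[C@@H](C1)B3OC(C)(C)C(C)(C)O3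
F3 | step 12 | tert-butyl (1(10)Z,4R,5R,6R,7R,8R)-4,5-epoxy-8-hydroxygermacr-1(10)-en-6-yl carbonate | C/C1=C/CC[C@@]2(C)O[C@@H]2[C@H](OC(=O)OC(C)(C)C)[C@H](C(C)C)[C@@H](C1)O
F4 | step 13 | (1(10)Z,4R,5R,6R,7R,8R)-4,5-epoxygermacr-1(10)-ene-6,8-diol | C/C1=C/CC[C@@]2(C)O[C@@H]2[C@H](O)[C@H](C(C)C)[C@@H](C1)O
F0 | step 9 | none | none
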